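Numbering and sourcing assumption: locants C1–C15 follow guaiane numbering (C1/C5 ring fusion, C4 and C10 the methyl carbinols, C6 the secondary carbinol, C7 bearing C11 with C12/C13), α is the face of H-1 and H-5, and hex-1-en-5-yne, methyl 2-(acetoxymethyl)acrylate and the D-fructose-derived Shi ketone are bought.

## Retrosynthetic overview

1. Target ⇐ selective diacetylation of the 4,6,10,11,12,13-hexol ⇐ dihydroxylation and 1,2-reduction of a 4α,10α-dihydroxyguai-11(13)-en-12,6α-olide.
2. Key disconnection C6–C7 (seven-membered ring, formed second): the SmI2 ketyl of a lactol-masked C6 aldehyde adds to the β-carbon C7 of a 2-(acetoxymethyl)enoate; acetate loss and lactonisation follow in the same flask.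
3. The enoate arm comes from cross-metathesis of a butenyl side chain; the C4 carbinol comes from hydration of an exocyclic methylene on a cis-fused cyclopentane γ-lactone.
4. Disconnection C1–C5 (five-membered ring, formed first): an ester dienolate opens an (R,R)-trisubstituted epoxide 5-exo; Shi epoxidation supplies the absolute configuration.
5. The acyclic trienoate ⇐ alkyne carboalumination/oxirane opening, bromination, organocopper addition to methyl but-2-ynoate.

## Route

Step 1
Reactants: 1 hex-1-en-5-yne, 2 oxirane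
Product: 5 (3E)-4-methylocta-3,7-dien-1-ol, via alkenylalane 3 (not isolated), via lithium alanate 4 (not isolated)
Conditions: Me3Al (2 equiv), Cp2ZrCl2 (0.25 equiv), CH2Cl2, 0 °C → rt; evaporate; nBuLi, hexane/THF, −78 → 0 °C; oxirane, −78 °C → rt; aq. HCl
Reagents that add atoms: trimethylaluminium, C[Al](C)C
Why: Negishi zirconium-catalysed syn-methylalumination of the terminal alkyne (the isolated vinyl group is left alone) fixes the E trisubstituted olefin, and the derived alanate opens oxirane with retention of olefin geometry.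

Step 2
Reactants: 5 (3E)-4-methylocta-3,7-dien-1-ol
Product: 6 (5E)-8-bromo-5-methylocta-1,5-diene
Conditions: CBr4, PPh3, CH2Cl2, 0 °C
Reagents that add atoms: carbon tetrabromide, BrC(Br)(Br)Br
Why: Appel bromination converts the primary alcohol under neutral conditions and leaves both olefins untouched.

Step 3
Reactants: 6 (5E)-8-bromo-5-methylocta-1,5-diene, 7 methyl but-2-ynoate
Product: 11 methyl (2E,6E)-3,7-dimethylundeca-2,6,10-trienoate, via Grignard reagent 8 (not isolated), via alkylcopper reagent 9 (not isolated), via alkenylcopper adduct 10 (not isolated)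
Conditions: Mg, THF; CuBr·SMe2 (1 equiv), THF/Me2S, −45 °C; 7, −78 °C; aq. NH4Cl
Reagents that add atoms: none
Why: Syn-carbocupration of the ynoate by the Grignard-derived organocopper reagent at −78 °C, followed by protonolysis, places the new chain trans to the ester and gives the 2E enoate.

Step 4
Reactants: 11 methyl (2E,6E)-3,7-dimethylundeca-2,6,10-trienoate
Product: 12 methyl (2E)-5-[(2R,3R)-3-(but-3-en-1-yl)-3-methyloxiran-2-yl]-3-methylpent-2-enoate
Conditions: D-fructose-derived Shi ketone (0.3 equiv), KHSO5 (as 2KHSO5·KHSO4·K2SO4, 1.4 equiv), K2CO3, Bu4NHSO4, MeCN/CH2(OMe)2/aq. Na2B4O7–Na2EDTA buffer, 0 °C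
Reagents that add atoms: potassium peroxymonosulfate, [K+].[O-]S(=O)(=O)OO
Why: Shi asymmetric epoxidation attacks only the electron-rich trisubstituted olefin (not the enoate or the vinyl group) through the spiro transition state that gives the (R,R)-epoxide, which fixes C10 directly and C1 after the inversion in step 5.

Step 5
Reactants: 12 methyl (2E)-5-[(2R,3R)-3-(but-3-en-1-yl)-3-methyloxiran-2-yl]-3-methylpent-2-enoate
Product: 15 (3R,3aR,6aR)-3-(but-3-en-1-yl)-3-methyl-6-methylidenehexahydro-1H-cyclopenta[c]furan-1-one, via lithium dienolate 13 (not isolated), via hydroxy ester 14 (not isolated)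
Conditions: LiN(iPr)2 (2.2 equiv), THF, −78 °C → rt; AcOH, −78 °C; PPTS (cat.), CH2Cl2, rt
Reagents that add atoms: none
Why: Kinetic deprotonation of the methyl group syn to the ester gives the cross-conjugated dienolate, whose α-carbon opens the epoxide in a 5-exo-tet SN2 reaction (Stork-type epoxide–enolate cyclisation, inversion at C1, retention at C10), and lactonisation of the tertiary alkoxide together with kinetic α-protonation locks C5 cis to C1.

Step 6
Reactants: 15 (3R,3aR,6aR)-3-(but-3-en-1-yl)-3-methyl-6-methylidenehexahydro-1H-cyclopenta[c]furan-1-one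
Product: 16 (3R,3aR,6R,6aR)-3-(but-3-en-1-yl)-6-hydroxy-3,6-dimethylhexahydro-1H-cyclopenta[c]furan-1-one
Conditions: Mn(dpm)3 (10 mol%, dpm = dipivaloylmethanato), PhSiH3 (2 equiv), O2 (1 atm), iPrOH/CH2Cl2, 0 °C
Reagents that add atoms: dioxygen, O=O
Why: Mukaiyama hydrogen-atom-transfer hydration forms the tertiary radical from the 1,1-disubstituted olefin much faster than a secondary radical from the vinyl group, and O2 is captured on the convex face anti to the lactone carbonyl, so the C4 hydroxyl ends cis to H-5.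

Step 7
Reactants: 16 (3R,3aR,6R,6aR)-3-(but-3-en-1-yl)-6-hydroxy-3,6-dimethylhexahydro-1H-cyclopenta[c]furan-1-one
Product: 17 (3R,3aR,6R,6aR)-3-(but-3-en-1-yl)-3,6-dimethylhexahydro-1H-cyclopenta[c]furan-1,6-diol (lactol; both C1 anomers)
Conditions: iBu2AlH (2.5 equiv), CH2Cl2, −78 °C; aq. KNaC4H4O6
Reagents that add atoms: none
Why: Half-reduction of the γ-lactone stops at the lactol because the tetrahedral aluminium hemiacetal is stable at −78 °C, and the lactol keeps C5 locked cis.

Step 8
Reactants: 17 (3R,3aR,6R,6aR)-3-(but-3-en-1-yl)-3,6-dimethylhexahydro-1H-cyclopenta[c]furan-1,6-diol, 18 methyl 2-(acetoxymethyl)acrylate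
Product: 19 methyl (2E)-2-(acetoxymethyl)-5-[(3R,3aR,6R,6aR)-1,6-dihydroxy-3,6-dimethylhexahydro-1H-cyclopenta[c]furan-3-yl]pent-2-enoate
Conditions: 18 (5 equiv), second-generation Hoveyda–Grubbs catalyst (5 mol%), CH2Cl2, 40 °C
Reagents that add atoms: none
Why: Olefin cross-metathesis of the monosubstituted olefin with an excess of the 2-substituted acrylate tolerates the lactol and tertiary alcohols and gives the more stable trisubstituted enoate with the chain trans to the ester.

Step 9
Reactants: 19 methyl (2E)-2-(acetoxymethyl)-5-[(3R,3aR,6R,6aR)-1,6-dihydroxy-3,6-dimethylhexahydro-1H-cyclopenta[c]furan-3-yl]pent-2-enoate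
Product: 22 (1R,4R,5S,6S,7S,10R)-4,10-dihydroxyguai-11(13)-en-12,6-olide (4α,10α-dihydroxy-1αH,5αH-guai-11(13)-en-12,6α-olide), via hydroxy aldehyde 20 (not isolated), via hydroxy acrylate 21 (not isolated)
Conditions: SmI2 (3 equiv), HMPA (12 equiv), THF, −20 °C → rt, slow addition of 19; aq. NH4Cl; PPTS (cat.), CH2Cl2, rt
Reagents that add atoms: none
Why: Proposed new method: the lactol equilibrates with hydroxy aldehyde 20, whose samarium ketyl (the C6 carbonyl carbon acting as a nucleophile) adds 7-exo-trig to the electrophilic enoate β-carbon C7 through a chair-like transition state with the samarium alkoxide and the enoate pseudo-equatorial and anti, which sets 6α-O and 7β-C as in the natural 5αH,6βH,7αH guaianolides, after which the samarium enolate expels acetate and the C6 alkoxide lactonises; the closest known reaction type is the SmI2 ketyl–olefin cyclisation onto enoates with β-elimination of an allylic leaving group, and reduction of the allylic acetate first would give an allylsamarium that forms the same C6–C7 bond.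

Step 10
Reactants: 22 (1R,4R,5S,6S,7S,10R)-4,10-dihydroxyguai-11(13)-en-12,6-olide
Product: 23 (1R,4R,5S,6S,7S,10R)-guai-11(13)-ene-4,6,10,12-tetrol
Conditions: iBu2AlH (6 equiv), CH2Cl2, −78 → 0 °C; aq. KNaC4H4O6
Reagents that add atoms: none
Why: Excess iBu2AlH reduces the α-methylene lactone by 1,2-hydride delivery to the allylic 1,4-diol without conjugate reduction.

Step 11
Reactants: 23 (1R,4R,5S,6S,7S,10R)-guai-11(13)-ene-4,6,10,12-tetrol
Product: 24 (1R,4R,5S,6S,7R,10R)-guaiane-4,6,10,11,12,13-hexol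
Conditions: OsO4 (2 mol%), NMO (1.5 equiv), acetone/H2O, rt
Reagents that add atoms: N-methylmorpholine N-oxide, C[N+]1([O-])CCOCC1; water, O
Why: Upjohn dihydroxylation of the only olefin gives the 11,13-diol, and C11 is not a stereocentre because it carries two identical CH2OH arms.

Step 12
Reactants: 24 (1R,4R,5S,6S,7R,10R)-guaiane-4,6,10,11,12,13-hexol
Product: 25 (1R,4R,5S,6S,7R,10R)-4,6,10,11-tetrahydroxyguaiane-12,13-diyl diacetate
Conditions: Ac2O (2.2 equiv), pyridine, CH2Cl2, −20 → 0 °C
Reagents that add atoms: acetic anhydride, CC(=O)OC(C)=O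
Why: Rate-selective acylation esterifies only the two primary hydroxyls at low temperature without DMAP, leaving the hindered secondary and the three tertiary hydroxyls free.

## Compound list

1 | hex-1-en-5-yne | C#CCCC=C | starting material
2 | oxirane | C1CO1 | starting material
3 | dimethyl[(1E)-2-methylhexa-1,5-dien-1-yl]alane | C=CCC/C(C)=C/[Al](C)C | intermediate
4 | lithium butyl(dimethyl)[(1E)-2-methylhexa-1,5-dien-1-yl]aluminate | [Li+].C=CCC/C(C)=C/[Al-](C)(C)CCCC | intermediate
5 | (3E)-4-methylocta-3,7-dien-1-ol | OCC/C=C(\C)CCC=C | intermediate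
6 | (5E)-8-bromo-5-methylocta-1,5-diene | BrCC/C=C(\C)CCC=C | intermediate
7 | methyl but-2-ynoate | CC#CC(=O)OC | starting material
8 | [(3E)-4-methylocta-3,7-dien-1-yl]magnesium bromide | C=CCC/C(C)=C/CC[Mg]Br | intermediate
9 | [(3E)-4-methylocta-3,7-dien-1-yl]copper | C=CCC/C(C)=C/CC[Cu] | intermediate
10 | alkenylcopper adduct (copper on C2 of the enoate, cis to the new chain) | COC(=O)/C([Cu])=C(\C)CC/C=C(\C)CCC=C | intermediate
11 | methyl (2E,6E)-3,7-dimethylundeca-2,6,10-trienoate | COC(=O)/C=C(\C)CC/C=C(\C)CCC=C | intermediate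
12 | methyl (2E)-5-[(2R,3R)-3-(but-3-en-1-yl)-3-methyloxiran-2-yl]-3-methylpent-2-enoate | COC(=O)/C=C(\C)CC[C@H]1O[C@]1(C)CCC=C | intermediate
13 | lithium dienolate of 12 (deprotonated at the 3-methyl group) | [Li+].COC([O-])=CC(=C)CC[C@H]1O[C@]1(C)CCC=C | intermediate
14 | methyl (1R,5R)-5-[(2R)-2-hydroxyhex-5-en-2-yl]-2-methylidenecyclopentane-1-carboxylate | COC(=O)[C@H]1C(=C)CC[C@H]1[C@](C)(O)CCC=C | intermediate
15 | (3R,3aR,6aR)-3-(but-3-en-1-yl)-3-methyl-6-methylidenehexahydro-1H-cyclopenta[c]furan-1-one | O=C1O[C@](C)(CCC=C)[C@@H]2CCC(=C)[C@H]12 | intermediate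
16 | (3R,3aR,6R,6aR)-3-(but-3-en-1-yl)-6-hydroxy-3,6-dimethylhexahydro-1H-cyclopenta[c]furan-1-one | O=C1O[C@](C)(CCC=C)[C@@H]2CC[C@@](C)(O)[C@H]12 | intermediate
17 | (3R,3aR,6R,6aR)-3-(but-3-en-1-yl)-3,6-dimethylhexahydro-1H-cyclopenta[c]furan-1,6-diol (both C1 anomers) | OC1O[C@](C)(CCC=C)[C@@H]2CC[C@@](C)(O)[C@H]12 | intermediate
18 | methyl 2-(acetoxymethyl)acrylate | C=C(COC(C)=O)C(=O)OC | starting material
19 | methyl (2E)-2-(acetoxymethyl)-5-[(3R,3aR,6R,6aR)-1,6-dihydroxy-3,6-dimethylhexahydro-1H-cyclopenta[c]furan-3-yl]pent-2-enoate | OC1O[C@](C)(CC/C=C(\COC(C)=O)C(=O)OC)[C@@H]2CC[C@@](C)(O)[C@H]12 | intermediate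
20 | methyl (2E,6R)-2-(acetoxymethyl)-6-[(1R,2R,3R)-2-formyl-3-hydroxy-3-methylcyclopentyl]-6-hydroxyhept-2-enoate (ring-opened tautomer of 19) | O=C[C@H]1[C@](C)(O)CC[C@H]1[C@](C)(O)CC/C=C(\COC(C)=O)C(=O)OC | intermediate
21 | methyl (1R,4R,5S,6S,7S,10R)-4,6,10-trihydroxyguai-11(13)-en-12-oate | C=C(C(=O)OC)[C@@H]1CC[C@@](C)(O)[C@@H]2CC[C@@](C)(O)[C@@H]2[C@H]1O | intermediate
22 | (1R,4R,5S,6S,7S,10R)-4,10-dihydroxyguai-11(13)-en-12,6-olide | C=C1C(=O)O[C@H]2[C@H]1CC[C@@](C)(O)[C@@H]3CC[C@@](C)(O)[C@H]23 | intermediate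
23 | (1R,4R,5S,6S,7S,10R)-guai-11(13)-ene-4,6,10,12-tetrol | C=C(CO)[C@@H]1CC[C@@](C)(O)[C@@H]2CC[C@@](C)(O)[C@@H]2[C@H]1O | intermediate
24 | (1R,4R,5S,6S,7R,10R)-guaiane-4,6,10,11,12,13-hexol | OCC(O)(CO)[C@@H]1CC[C@@](C)(O)[C@@H]2CC[C@@](C)(O)[C@@H]2[C@H]1O | intermediate
25 | (1R,4R,5S,6S,7R,10R)-4,6,10,11-tetrahydroxyguaiane-12,13-diyl diacetate (CNP0179913.1) | CC(=O)OCC(O)(COC(C)=O)[C@@H]1CC[C@@](C)(O)[C@@H]2CC[C@@](C)(O)[C@@H]2[C@H]1O | target

## Step count and risk

Total steps: 12. Longest linear sequence: 12 (from hex-1-en-5-yne).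

**Step 9 (most likely to fail).** The aldehyde is present only as the minor open form of the lactol, so SmI2 may reduce the acetoxymethyl enoate without ring closure (the allylsamarium being quenched by the free hydroxyls), and the C6/C7 diastereoselectivity of a seven-membered closure is not assured. The fallback sets out from 17 and returns at 22. Cross-metathesis of 17 with methyl 2-(bromomethyl)acrylate (second-generation Hoveyda–Grubbs catalyst, CH2Cl2, 40 °C) gives methyl (2Z)-2-(bromomethyl)-5-[(3R,3aR,6R,6aR)-1,6-dihydroxy-3,6-dimethylhexahydro-1H-cyclopenta[c]furan-3-yl]pent-2-enoate F1. Zinc dust in THF/aq. NH4Cl then generates the 2-(methoxycarbonyl)allylzinc, which adds through its γ-carbon to the aldehyde released from the lactol in water (Barbier allylation, known to tolerate lactols), and the hydroxy acrylate lactonises to 22.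

**Step 5.** The ester dienolate may open the hindered epoxide too slowly and condense with itself, or give a trans hydroxy ester that cannot lactonise.

**Step 6.** The vinyl group may also be hydrated, and the facial selectivity of radical oxygenation at C4 may be modest. The fallback sets out from 15 and returns at 16, replacing radical hydration by epoxidation and hydride opening. mCPBA (1.05 equiv, CH2Cl2, NaHCO3, 0 °C) epoxidises the 1,1-disubstituted olefin in preference to the vinyl group from the convex face to give (3R,3aR,6R,6aR)-3-(but-3-en-1-yl)-3-methyltetrahydrospiro[cyclopenta[c]furan-6,2'-oxiran]-1-one F2. LiAlH4 in THF at 0 °C opens the spiro-epoxide at its CH2 terminus and reduces the lactone, giving (1R,2S,3R)-3-[(2R)-2-hydroxyhex-5-en-2-yl]-2-(hydroxymethyl)-1-methylcyclopentan-1-ol F3. TEMPO (cat.)/PhI(OAc)2 in CH2Cl2 oxidises the primary alcohol through the lactol to lactone 16.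

## Further compounds

F1 | step 9 | methyl (2Z)-2-(bromomethyl)-5-[(3R,3aR,6R,6aR)-1,6-dihydroxy-3,6-dimethylhexahydro-1H-cyclopenta[c]furan-3-yl]pent-2-enoate | OC1O[C@](C)(CC/C=C(\CBr)C(=O)OC)[C@@H]2CC[C@@](C)(O)[C@H]12
F2 | step 6 | (3R,3aR,6R,6aR)-3-(but-3-en-1-yl)-3-methyltetrahydrospiro[cyclopenta[c]furan-6,2'-oxiran]-1-one | O=C1O[C@](C)(CCC=C)[C@@H]2CC[C@@]3(OC3)[C@H]12
F3 | step 6 | (1R,2S,3R)-3-[(2R)-2-hydroxyhex-5-en-2-yl]-2-(hydroxymethyl)-1-methylcyclopentan-1-ol | OC[C@H]1[C@](C)(O)CC[C@H]1[C@](C)(O)CCC=C
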